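Readings and results were generated by integration with constants of no real substance, and the scatter is random.

The noon run holds 18.3 times the base of the spring run, at the same charges of substrate, partner and protic impurity. Substrate is fed over 5.0 h into the other components.

the same everywhere: substrate 0.10 M (fed, over 5.0 h)
- spring: partner 0.95 equiv; base 0.0071 equiv; protic impurity 0.10 M; run made earlier; the fed solution adds 0.25 times the starting volume
- noon: partner 0.95 equiv; base 0.13 equiv; protic impurity 0.10 M; run made earlier; the fed solution adds 0.25 times the starting volume
- Monday's: partner 0.950 equiv; base 0.00600 equiv; protic impurity 0.100 M; the fed solution adds 0.25 times the starting volume; time 20 h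
- Friday's: partner 0.950 equiv; base 0.0120 equiv; protic impurity 0.100 M; the fed solution adds 0.25 times the starting volume; time 20 h
- Wednesday's: partner 0.950 equiv; base 0.0250 equiv; protic impurity 0.100 M; the fed solution adds 0.25 times the starting volume; time 20 h
- Saturday's: partner 0.950 equiv; base 0.0500 equiv; protic impurity 0.100 M; the fed solution adds 0.25 times the starting volume; time 20 h
- Tuesday's: partner 0.950 equiv; base 0.100 equiv; protic impurity 0.100 M; the fed solution adds 0.25 times the starting volume; time 20 h

- spring (time / h: product / %, substrate / %): 1.50: 0, 27.8; 3.00: 1.0, 60.0; 5.00: 0.7, 99.1; 6.00: 0, 100.4; 8.00: 2.4, 96.2; 10.0: 15.5, 86.7
- noon (time / h: product / %, substrate / %): 0.833: 0, 15.6; 1.33: 0, 25.8; 2.00: 0, 41.2; 4.00: 0.8, 80.6; 6.00: 0, 100.2; 10.0: 0, 98.5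

(each reading ± 1 percentage point)

- amounts are per litre of the starting volume; all of the dose is in the solution fed
- the analysis behind the earlier runs scatters by 1 percentage point, standard deviation
- steps thought possible: substrate + partner + by-product -> product + 2 by-product; substrate + partner -> product + by-product; base + by-product <-> salt; partner + protic impurity -> quenched reagent
- "hardly changes" means that all values lie within two and a half points (for a concentration: within two and a half percent of the largest)
- percentages count the whole charge, also what has not yet gone in

1. amount of product at the end, in percent of the substrate charged for Monday's, Friday's, Wednesday's, Saturday's, Tuesday's, in this order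
2. the shape of the row from first to last (rises, then falls / hardly changes / falls all the way / rises all the way / falls, then rises)

What do the readings show? In the spring run, product reads 2.4 % at 8.00 h and 15.5 % at 10.0 h. In the noon run, it reads 0 % at 10.0 h.

What kind of rise is the spring one? It looks like autocatalysis, so I go to logarithms. Those two readings give 2.47 h per power of ten. I call this the decade time: the hours product needs to grow tenfold.

Is that firm? No. The lower reading is 2.4 % against a scatter of 1 percentage point, so the decade time is a rough reading.

How far did the spring run climb after its feed ended? By 2.03 powers of ten, counted back from its last reading.

And the weak spot? I assume that the decade time grows in proportion to the base, with by-product held as salt. No reading proves this, but the noon run can test it. There the decade time becomes 45.2 h, so the 5.00 h after its feed hold 0.111 powers of ten. A flat reading fits that.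

What does this give for the new row? Each flask has 15.0 h after its feed. Monday's decade time is 2.09 h, which gives 7.18 powers of ten. Wednesday's is 8.69 h, which gives 1.73. Tuesday's gives 0.431. So I expect the row to fall, with the break near Wednesday's.

Does partner wait that long? No reading shows partner, and the protic impurity may consume it. My count is therefore generous.

The forecast gives 65 %, 45 %, 4 %, 2 % and 1.8 %, with the shape falls all the way. Its ground is this: “That is autocatalysis by the by-product, which the base holds back as salt until the base is used up.” My count gives an order, not those numbers.

The flask gives 39.8 %, 32.3 %, 1.81 %, 0.434 % and 0.253 %, with the shape falls all the way, the shape forecast. The widest gap is at Monday's, 65 % against 39.8 %.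

    substrate + partner + by-product → product + 2 by-product (k = 570 /M²/h)
    substrate + partner → product + by-product (k = 0.00270 /M/h)
    base + by-product ⇌ salt, settled at all times (K = 3500 /M)
    partner + protic impurity → quenched reagent (k = 1.60 /M/h)

On Monday's, the reckoned decade time of 2.09 h is about half the 4.3 h nominal half-life of partner by the step with protic impurity alone, a figure for the concentrations as charged, and that flask ends with 39.8 % product and 0 % of its partner. On Wednesday's, the decade time reckoned the same way, 8.69 h, is longer than that Monday half-life, and at 20.0 h that flask holds 1.81 % product with 24.6 % of its partner.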